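Target stops rising in the west run from 0.833 d: at 2.50 d it reads 67.6%, with 31.5% of starting material still beside it.

the same everywhere: reagent 0.0475 M (fed, over 40 min); free catalyst 0.29 mM
- north-west: starting material 0.025 M; second substrate 0.010 M; run made earlier
- west: starting material 0.038 M; second substrate 0.010 M; run made earlier
- east: starting material 0.050 M; second substrate 0.020 M; run made earlier
- flask: starting material 0.050 M; second substrate 0.0100 M; time 2.5 d

| run | time / d | starting material / % | target / % |
|---|---|---|---|
| north-west | 0.417 | 25.1 | 75.8 |
| north-west | 0.833 | 23.0 | 76.4 |
| north-west | 1.25 | 23.0 | 76.9 |
| north-west | 1.67 | 23.3 | 76.6 |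
| north-west | 2.00 | 23.5 | 76.9 |
| north-west | 2.50 | 23.0 | 76.4 |
| west | 0.208 | 40.1 | 59.1 |
| west | 0.333 | 34.8 | 64.6 |
| west | 0.500 | 32.7 | 66.0 |
| west | 0.833 | 32.0 | 67.9 |
| west | 1.67 | 31.1 | 67.4 |
| west | 2.50 | 31.5 | 67.6 |
| east | 0.208 | 57.3 | 42.7 |
| east | 0.625 | 54.2 | 45.0 |
| east | 1.25 | 53.8 | 45.1 |
| east | 1.67 | 54.1 | 45.5 |
| east | 2.50 | 54.7 | 45.0 |

(readings scatter by 0.5 percentage points)

- the reaction counts as stopped when no species that holds the starting material changes by six tenths of a point or more over the second half of the time

1. which holds at 2.5 d: what has brought the reaction to rest, or that it has not come to rest (no working catalyst is left / the reagent has run out first / forward and back rates have come level / it is still moving / all of the starting material has reacted)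
2. part of the starting material gone at 2.5 d
3. the target standing at 2.5 d, as a percentage of the starting material charged
4. amount of target if the flask were left three thousand times as long, in percent of the starting material charged

You need two amounts. The first is the spare reagent: its charge less the second substrate, taken here as consuming reagent one for one. In this flask that is 0.0375 M.

The second comes from the rest quotient K, c(target) / (c(starting material) · c(reagent)) at rest, the equilibrium constant. The last west reading gives K = 182 M⁻¹. The last north-west and east readings give 181 M⁻¹ and 165 M⁻¹. Its inverse, the back amount, is 0.00550 M.

Now solve both ends. With the back amount far below both charges, target approaches the smaller charge. In this flask that is the spare reagent, the limiting reagent, at 75.0% of the starting material charged. With the back amount far above both charges, target is near K times the product of the two charges. In this flask the spare reagent stands at 6.82 back amounts, between the ends.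

To join them, solve K = x / ((c(starting material) − x)(c(spare reagent) − x)), with x the target formed. You get 0.0295 M, or 59.1%. That is your figure for target, now and after long standing.

The forecast says forward and back rates have come level. It gives 59% gone (56.5% to 62%), 59% target (56% to 61.5%) and 59% target on the long standing asked for (56% to 62%). Its ground: “near-constant value points to an equilibrium”.

In the flask, forward and back rates have come level, with 59.3% gone, 58.9% target and 58.9% target on the long standing asked for.

    starting material + free catalyst → spent catalyst A (k = 0.0123 M⁻¹ min⁻¹)
    free catalyst → spent catalyst B (k = 2.08 × 10⁻⁶ min⁻¹)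
    starting material + reagent + free catalyst ⇌ free catalyst + target (K = 180 M⁻¹, k = 707 M⁻² min⁻¹)
    second substrate + reagent + free catalyst → free catalyst + second product (k = 6820 M⁻² min⁻¹)

This flask's end state gives a quotient of 180 M⁻¹. Now take a neighbour flask with 0.0060 M of second substrate, all else held. Its spare reagent is 0.0415 M. With K at 182 M⁻¹, the same equation gives 0.0318 M, or 63.7%. The neighbour flask holds 63.5% target and 36.2% starting material at 2.50 d.

The readings are calculated on assumed constants; noise was put on by code.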